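**Retrosynthetic overview**

1. Locants: upper flavan unit O1, C2–C4, ring A (C4a–C8a), ring B; lower unit primed. The last operations are hydrogenolysis of eight benzyl ethers and MnO2 oxidation of a C4' carbinol to C4'=O; until then that carbinol serves as a stereocontrol element.
2. C2, C3, C2' and C3' come from one double hydroboration–oxidation of a bis(2-aryl-4H-chromene), with boron entering C3/C3' anti to the C4 aryl group and the C4' silyl ether.
3. Both pyran rings C are closed by a double ring-closing metathesis that forms C2=C3 and C2'=C3'. The enabling feature: in each unit O1 sits on C8a, ortho to C4a, which carries the C4–C3 arm, and C2 bears only O1 and ring B. C2 can therefore enter as the carbonyl carbon of the same tribenzyl gallate ester (twice) and be methylenated to an aryl enol ether facing a C3 alkene.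
4. The C4–C8' bond comes from an aromatic Claisen rearrangement of a 7'-O-allyl ether of 2,4-dihydroxybenzaldehyde to C8', with 1,3-chirality transfer (ether from CBS reduction and Mitsunobu inversion). The C4' carbinol comes from an asymmetric Nozaki–Hiyama–Kishi vinylation.
5. Ring order: rings A and B are bought; lower ring C closes first and upper ring C second, in the same flask.

Key step: step 11

Remark: in the two-fold steps 10 and 12 the two sites react in the same flask in either order, so half-converted species are not listed; the mono-cyclised species of step 11 is listed because the order of ring closure is part of the design.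

Step 1
Reactants: 1 4-(benzyloxy)-2-hydroxybenzaldehyde; 2 3,4,5-tris(benzyloxy)benzoic acid
Product: 3 5-(benzyloxy)-2-formylphenyl 3,4,5-tris(benzyloxy)benzoate
Conditions: EDC·HCl, DMAP (cat.), CH2Cl2, 0 °C to rt
Reagents that add atoms: none
Why: Steglich esterification of the phenol brings in ring B and C2 of the upper unit at the acid oxidation level and at the same time protects O1; no stereocentre is formed.

Step 2
Reactants: 3 5-(benzyloxy)-2-formylphenyl 3,4,5-tris(benzyloxy)benzoate; 4 (acetylmethylene)triphenylphosphorane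
Product: 5 5-(benzyloxy)-2-[(1E)-3-oxobut-1-en-1-yl]phenyl 3,4,5-tris(benzyloxy)benzoate
Conditions: CH2Cl2, 40 °C
Reagents that add atoms: none
Why: Wittig olefination with a stabilised ylide should give the (E)-enone and leave the aryl ester untouched.

Step 3
Reactants: 5 5-(benzyloxy)-2-[(1E)-3-oxobut-1-en-1-yl]phenyl 3,4,5-tris(benzyloxy)benzoate
Product: 6 5-(benzyloxy)-2-[(1E,3R)-3-hydroxybut-1-en-1-yl]phenyl 3,4,5-tris(benzyloxy)benzoate
Conditions: (S)-2-methyl-CBS-oxazaborolidine (15 mol %), catecholborane, toluene, −78 °C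
Reagents that add atoms: none
Why: Corey–Bakshi–Shibata 1,2-reduction of the enone; with the styryl group as the large substituent the (S)-catalyst should deliver hydride to give the (R)-carbinol.

Step 4
Reactants: 6 5-(benzyloxy)-2-[(1E,3R)-3-hydroxybut-1-en-1-yl]phenyl 3,4,5-tris(benzyloxy)benzoate; 7 2,4-dihydroxybenzaldehyde
Product: 8 5-(benzyloxy)-2-[(1E,3S)-3-(4-formyl-3-hydroxyphenoxy)but-1-en-1-yl]phenyl 3,4,5-tris(benzyloxy)benzoate
Conditions: PPh3, DIAD, toluene, −20 to 0 °C
Reagents that add atoms: none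
Why: Mitsunobu etherification of the more acidic, non-chelated 4-OH of 7 with SN2 inversion gives the (S)-ether; the ortho acyloxy group lowers the donor strength of the styrene and so disfavours ionisation and SN2' attack.

Step 5
Reactants: 8 5-(benzyloxy)-2-[(1E,3S)-3-(4-formyl-3-hydroxyphenoxy)but-1-en-1-yl]phenyl 3,4,5-tris(benzyloxy)benzoate
Product: 9 5-(benzyloxy)-2-[(1S,2E)-1-(3-formyl-2,6-dihydroxyphenyl)but-2-en-1-yl]phenyl 3,4,5-tris(benzyloxy)benzoate
Conditions: Eu(fod)3 (10 mol %; fod = 6,6,7,7,8,8,8-heptafluoro-2,2-dimethyloctane-3,5-dionate), toluene, 80 °C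
Reagents that add atoms: none
Why: Aromatic Claisen [3,3] rearrangement; the hydrogen bond between the 8a'-OH and the formyl group localises the C7'=C8' bond so the allyl group should migrate to C8', and a chair transition state with the methyl group equatorial transfers the C–O chirality to C4 (S) and gives the (E)-propenyl group.

Step 6
Reactants: 9 5-(benzyloxy)-2-[(1S,2E)-1-(3-formyl-2,6-dihydroxyphenyl)but-2-en-1-yl]phenyl 3,4,5-tris(benzyloxy)benzoate
Product: 10 5-(benzyloxy)-2-{(1S,2E)-1-[6-(benzyloxy)-3-formyl-2-hydroxyphenyl]but-2-en-1-yl}phenyl 3,4,5-tris(benzyloxy)benzoate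
Conditions: BnBr, NaHCO3, KI (cat.), MeCN, 60 °C
Reagents that add atoms: benzyl bromide, BrCc1ccccc1
Why: Williamson benzylation under weak base should take only the non-chelated 7'-OH (para to the formyl group), as in the known selective 4-O-alkylation of 2,4-dihydroxybenzaldehydes.

Step 7
Reactants: 10 5-(benzyloxy)-2-{(1S,2E)-1-[6-(benzyloxy)-3-formyl-2-hydroxyphenyl]but-2-en-1-yl}phenyl 3,4,5-tris(benzyloxy)benzoate; 2 3,4,5-tris(benzyloxy)benzoic acid
Product: 11 bis-gallate aldehyde
Conditions: EDC·HCl, DMAP, CH2Cl2, rt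
Reagents that add atoms: none
Why: A second Steglich esterification, now at the remaining chelated phenol O1', brings in ring B' and C2' of the lower unit; no stereocentre is touched.

Step 8
Reactants: 11 bis-gallate aldehyde
Product: 13 (S)-vinyl carbinol, via trimethylsilyl ether 12 (not isolated)
Conditions: CH2=CHBr, CrCl2 (10 mol %), chiral 2-(4-isopropyloxazolin-2-yl)aryl methanesulfonamide ligand (12 mol %; the antipode that leads to the (S)-carbinol), Et3N, NiCl2 (2 mol %), Mn, Me3SiCl, THF/MeCN, rt; then aq. citric acid, THF, 0 °C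
Reagents that add atoms: vinyl bromide, C=CBr; chlorotrimethylsilane, C[Si](C)(C)Cl (silicon present only in 12)
Why: Catalytic asymmetric Nozaki–Hiyama–Kishi vinylation tolerates the two aryl esters, the ligand-bound chromium centre selects the aldehyde face that gives the (S)-carbinol (future C4'), and silylation of the chromium alkoxide prevents an acyl shift from O1'.

Step 9
Reactants: 13 (S)-vinyl carbinol
Product: 14 tert-butyldimethylsilyl ether of 13
Conditions: TBSOTf, 2,6-lutidine, CH2Cl2, −78 °C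
Reagents that add atoms: tert-butyldimethylsilyl triflate, CC(C)(C)[Si](C)(C)OS(=O)(=O)C(F)(F)F
Why: Silylation without a free alkoxide blocks the O1'-to-O4' acyl shift and turns the C4' oxygen into a bulky, poorly leaving group for steps 10 to 12.

Step 10
Reactants: 14 tert-butyldimethylsilyl ether of 13
Product: 15 bis(aryl enol ether)
Conditions: Cp2TiMe2 (6 equiv), toluene/THF, 70 °C, dark
Reagents that add atoms: dimethyltitanocene, C[Ti](C)(C1C=CC=C1)C1C=CC=C1
Why: Petasis methylenation (titanium methylidene, oxatitanacyclobutane) converts both aryl esters into 1-aryl-1-aryloxyethenes under non-basic conditions that spare the silyl ether, the benzyl ethers and both alkenes.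

Step 11
Reactants: 15 bis(aryl enol ether)
Product: 17 bis(4H-chromene), via mono-chromene enol ether 16 (not isolated)
Conditions: (H2IMes)(PCy3)Cl2Ru=CHPh (second-generation Grubbs catalyst, 15 mol %), degassed toluene (5 mM), 80 °C, argon sparge
Reagents that add atoms: none
Why: Olefin metathesis: the ruthenium carbene first engages the terminal vinyl group on C4' and adds across the O1' enol ether C2'=CH2 (metallacyclobutane, ethylene lost) to close the lower ring C as 16; a second cycle joins the propenyl carbon C3 to the O1 enol ether carbon C2 (propene lost) and closes the upper ring C. The closest known reactions are ring-closing metathesis of aryl enol ethers bearing an ortho allyl group to 4H-chromenes and of 1,1-disubstituted enol ethers to trisubstituted cyclic enol ethers. Both rings close in the six-membered mode onto a 1,1-disubstituted alkene and give endocyclic trisubstituted enol ethers C2=C3 and C2'=C3'. No stereocentre is created; C4 and C4' pass through unchanged and are the control elements for step 12. The step needs correct pairing, because the O1' enol ether could also reach the C4 propenyl group in a six-membered ring: this is secured by the faster initiation at the terminal vinyl group, whose carbene can reach only the O1' enol ether, so that this enol ether is consumed before the hindered internal propenyl group reacts. The two alkene arms cannot close onto each other because they sit meta on the lower ring A.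

Step 12
Reactants: 17 bis(4H-chromene)
Product: 19 diol, via bis(dihydroboryl) adduct 18 (not isolated)
Conditions: BH3·THF (excess), THF, 0 °C to rt; then 3 M NaOH, 30% H2O2, 0 °C
Reagents that add atoms: borane–tetrahydrofuran, [BH3-][O+]1CCCC1 (boron present only in 18); hydrogen peroxide, OO
Why: Hydroboration–oxidation: borane should add syn across each enol ether with boron on C3/C3' (β to the ring oxygen) from the face opposite the C4 aryl group and the C4' silyl ether, and oxidation with retention gives the 2,3-trans-3,4-trans arrangement in both rings, which sets C2 (R), C3 (S), C2' and C3'.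

Step 13
Reactants: 19 diol
Product: 20 triol
Conditions: Bu4NF, THF, 0 °C to rt
Reagents that add atoms: none
Why: Fluoride desilylation frees the C4' alcohol under basic conditions that cannot ionise the benzylic C4'–O bond.

Step 14
Reactants: 20 triol
Product: 21 octa-O-benzyl target
Conditions: activated MnO2, CH2Cl2, rt
Reagents that add atoms: none
Why: MnO2 should oxidise only the benzylic C4' alcohol (para to the C7' ether oxygen) and leave the aliphatic C3 and C3' alcohols; the C4' stereocentre is erased on purpose and the lower ring becomes the (2'R,3'R)-dihydroflavonol.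

Step 15
Reactants: 21 octa-O-benzyl target
Product: 22 CNP0321606.1
Conditions: H2 (1 atm), Pd(OH)2/C, THF/MeOH, rt
Reagents that add atoms: none
Why: Hydrogenolysis removes the eight benzyl ethers, as is routine for benzylated flavan-3-ols and dihydroflavonols, without touching the aryl ketone or the ring C–O bonds.

**Compound list**

1 | 4-(benzyloxy)-2-hydroxybenzaldehyde | O=Cc1ccc(OCc2ccccc2)cc1O | starting material
2 | 3,4,5-tris(benzyloxy)benzoic acid | OC(=O)c1cc(OCc2ccccc2)c(OCc2ccccc2)c(OCc2ccccc2)c1 | starting material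
3 | 5-(benzyloxy)-2-formylphenyl 3,4,5-tris(benzyloxy)benzoate | O=Cc1ccc(OCc2ccccc2)cc1OC(=O)c1cc(OCc2ccccc2)c(OCc2ccccc2)c(OCc2ccccc2)c1 | intermediate
4 | (acetylmethylene)triphenylphosphorane | CC(=O)C=P(c1ccccc1)(c1ccccc1)c1ccccc1 | starting material
5 | 5-(benzyloxy)-2-[(1E)-3-oxobut-1-en-1-yl]phenyl 3,4,5-tris(benzyloxy)benzoate | CC(=O)/C=C/c1ccc(OCc2ccccc2)cc1OC(=O)c1cc(OCc2ccccc2)c(OCc2ccccc2)c(OCc2ccccc2)c1 | intermediate
6 | 5-(benzyloxy)-2-[(1E,3R)-3-hydroxybut-1-en-1-yl]phenyl 3,4,5-tris(benzyloxy)benzoate | C[C@@H](O)/C=C/c1ccc(OCc2ccccc2)cc1OC(=O)c1cc(OCc2ccccc2)c(OCc2ccccc2)c(OCc2ccccc2)c1 | intermediate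
7 | 2,4-dihydroxybenzaldehyde | O=Cc1ccc(O)cc1O | starting material
8 | 5-(benzyloxy)-2-[(1E,3S)-3-(4-formyl-3-hydroxyphenoxy)but-1-en-1-yl]phenyl 3,4,5-tris(benzyloxy)benzoate | C[C@H](Oc1ccc(C=O)c(O)c1)/C=C/c1ccc(OCc2ccccc2)cc1OC(=O)c1cc(OCc2ccccc2)c(OCc2ccccc2)c(OCc2ccccc2)c1 | intermediate
9 | 5-(benzyloxy)-2-[(1S,2E)-1-(3-formyl-2,6-dihydroxyphenyl)but-2-en-1-yl]phenyl 3,4,5-tris(benzyloxy)benzoate (C4 is S, C4–C8' bond in place) | C/C=C/[C@H](c1c(O)ccc(C=O)c1O)c1ccc(OCc2ccccc2)cc1OC(=O)c1cc(OCc2ccccc2)c(OCc2ccccc2)c(OCc2ccccc2)c1 | intermediate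
10 | 5-(benzyloxy)-2-{(1S,2E)-1-[6-(benzyloxy)-3-formyl-2-hydroxyphenyl]but-2-en-1-yl}phenyl 3,4,5-tris(benzyloxy)benzoate | C/C=C/[C@H](c1c(OCc2ccccc2)ccc(C=O)c1O)c1ccc(OCc2ccccc2)cc1OC(=O)c1cc(OCc2ccccc2)c(OCc2ccccc2)c(OCc2ccccc2)c1 | intermediate
11 | bis-gallate aldehyde: 10 with the remaining phenol (O1') also esterified by 2; C4 (S), (E)-propenyl | C/C=C/[C@H](c1c(OCc2ccccc2)ccc(C=O)c1OC(=O)c1cc(OCc2ccccc2)c(OCc2ccccc2)c(OCc2ccccc2)c1)c1ccc(OCc2ccccc2)cc1OC(=O)c1cc(OCc2ccccc2)c(OCc2ccccc2)c(OCc2ccccc2)c1 | intermediate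
12 | trimethylsilyl ether of 13: formyl group of 11 converted into (S)-CH(OSiMe3)CH=CH2; C4 (S) | C/C=C/[C@H](c1c(OCc2ccccc2)ccc([C@@H](O[Si](C)(C)C)C=C)c1OC(=O)c1cc(OCc2ccccc2)c(OCc2ccccc2)c(OCc2ccccc2)c1)c1ccc(OCc2ccccc2)cc1OC(=O)c1cc(OCc2ccccc2)c(OCc2ccccc2)c(OCc2ccccc2)c1 | intermediate (not isolated)
13 | (S)-vinyl carbinol: formyl group of 11 converted into (S)-CH(OH)CH=CH2 (future C4'); C4 (S) | C/C=C/[C@H](c1c(OCc2ccccc2)ccc([C@@H](O)C=C)c1OC(=O)c1cc(OCc2ccccc2)c(OCc2ccccc2)c(OCc2ccccc2)c1)c1ccc(OCc2ccccc2)cc1OC(=O)c1cc(OCc2ccccc2)c(OCc2ccccc2)c(OCc2ccccc2)c1 | intermediate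
14 | tert-butyldimethylsilyl ether of 13; C4 (S), C4' (S) | C/C=C/[C@H](c1c(OCc2ccccc2)ccc([C@@H](O[Si](C)(C)C(C)(C)C)C=C)c1OC(=O)c1cc(OCc2ccccc2)c(OCc2ccccc2)c(OCc2ccccc2)c1)c1ccc(OCc2ccccc2)cc1OC(=O)c1cc(OCc2ccccc2)c(OCc2ccccc2)c(OCc2ccccc2)c1 | intermediate
15 | bis(aryl enol ether): 14 with both ester C=O groups replaced by C=CH2; C4 (S), C4' (S) | C/C=C/[C@H](c1c(OCc2ccccc2)ccc([C@@H](O[Si](C)(C)C(C)(C)C)C=C)c1OC(=C)c1cc(OCc2ccccc2)c(OCc2ccccc2)c(OCc2ccccc2)c1)c1ccc(OCc2ccccc2)cc1OC(=C)c1cc(OCc2ccccc2)c(OCc2ccccc2)c(OCc2ccccc2)c1 | intermediate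
16 | mono-chromene enol ether: lower ring C closed (C2'=C3', (4'S)-silyloxy-4H-chromene), upper enol ether and (E)-propenyl group still open; C4 (S) | C/C=C/[C@H](c1c(OCc2ccccc2)ccc2c1OC(c1cc(OCc3ccccc3)c(OCc3ccccc3)c(OCc3ccccc3)c1)=C[C@@H]2O[Si](C)(C)C(C)(C)C)c1ccc(OCc2ccccc2)cc1OC(=C)c1cc(OCc2ccccc2)c(OCc2ccccc2)c(OCc2ccccc2)c1 | intermediate (not isolated)
17 | bis(4H-chromene): (4S)-7-(benzyloxy)-4-[(tert-butyldimethylsilyl)oxy]-8-{(4S)-7-(benzyloxy)-2-[3,4,5-tris(benzyloxy)phenyl]-4H-chromen-4-yl}-2-[3,4,5-tris(benzyloxy)phenyl]-4H-chromene | CC(C)(C)[Si](C)(C)O[C@H]1C=C(c3cc(OCc4ccccc4)c(OCc4ccccc4)c(OCc4ccccc4)c3)Oc2c([C@H]3C=C(c5cc(OCc6ccccc6)c(OCc6ccccc6)c(OCc6ccccc6)c5)Oc4cc(OCc5ccccc5)ccc43)c(OCc3ccccc3)ccc21 | intermediate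
18 | bis(dihydroboryl) adduct of 17: BH2 on C3 and C3', trans to the C4 aryl group and to the C4' silyl ether; ring B and B' aryl groups trans to boron | CC(C)(C)[Si](C)(C)O[C@@H]1c2ccc(OCc3ccccc3)c([C@@H]3c4ccc(OCc5ccccc5)cc4O[C@H](c4cc(OCc5ccccc5)c(OCc5ccccc5)c(OCc5ccccc5)c4)[C@H]3B)c2O[C@H](c2cc(OCc3ccccc3)c(OCc3ccccc3)c(OCc3ccccc3)c2)[C@H]1B | intermediate (not isolated)
19 | diol: upper (2R,3S,4S)-4-arylflavan-3-ol, lower (2'R,3'R,4'R)-4'-silyloxyflavan-3'-ol, both rings 2,3-trans-3,4-trans, all phenols as benzyl ethers | CC(C)(C)[Si](C)(C)O[C@@H]1c2ccc(OCc3ccccc3)c([C@@H]3c4ccc(OCc5ccccc5)cc4O[C@H](c4cc(OCc5ccccc5)c(OCc5ccccc5)c(OCc5ccccc5)c4)[C@H]3O)c2O[C@H](c2cc(OCc3ccccc3)c(OCc3ccccc3)c(OCc3ccccc3)c2)[C@H]1O | intermediate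
20 | triol: 19 without the silyl group; upper (2R,3S,4S), lower (2'R,3'S,4'R)-flavan-3',4'-diol | O[C@@H]1c2ccc(OCc3ccccc3)c([C@@H]3c4ccc(OCc5ccccc5)cc4O[C@H](c4cc(OCc5ccccc5)c(OCc5ccccc5)c(OCc5ccccc5)c4)[C@H]3O)c2O[C@H](c2cc(OCc3ccccc3)c(OCc3ccccc3)c(OCc3ccccc3)c2)[C@H]1O | intermediate
21 | octa-O-benzyl target: (2R,3R)-7-(benzyloxy)-8-{(2R,3S,4S)-7-(benzyloxy)-3-hydroxy-2-[3,4,5-tris(benzyloxy)phenyl]chroman-4-yl}-3-hydroxy-2-[3,4,5-tris(benzyloxy)phenyl]chroman-4-one | O=C1c2ccc(OCc3ccccc3)c([C@@H]3c4ccc(OCc5ccccc5)cc4O[C@H](c4cc(OCc5ccccc5)c(OCc5ccccc5)c(OCc5ccccc5)c4)[C@H]3O)c2O[C@H](c2cc(OCc3ccccc3)c(OCc3ccccc3)c(OCc3ccccc3)c2)[C@H]1O | intermediate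
22 | CNP0321606.1: (2R,3R)-3,7-dihydroxy-8-[(2R,3S,4S)-3,7-dihydroxy-2-(3,4,5-trihydroxyphenyl)chroman-4-yl]-2-(3,4,5-trihydroxyphenyl)chroman-4-one | O=C1c2ccc(O)c([C@@H]3c4ccc(O)cc4O[C@H](c4cc(O)c(O)c(O)c4)[C@H]3O)c2O[C@H](c2cc(O)c(O)c(O)c2)[C@H]1O | target

**Step count and risks**

Total step count: 15. Longest linear sequence: 15 steps (from 1; compounds 2, 4 and 7 are bought).

Steps most likely to fail:

1. Step 11 (double ring-closing metathesis). Closure onto the hindered 1,1-disubstituted enol ethers may be slow, and if the internal propenyl group initiates early the O1' enol ether may pair with the wrong alkene. The fallback sets out from 14 and closes the lower ring by intramolecular carbonyl olefination instead: the Takai–Utimoto titanium ethylidene reagent (TiCl4, Zn, PbCl2 cat., CH3CHBr2, TMEDA, THF, 65 °C) is expected to form a titanium alkylidene only at the terminal vinyl group, which olefinates the neighbouring O1' ester to give lower-chromene upper-ester F1. Petasis methylenation of the remaining ester (Cp2TiMe2, toluene, 70 °C) gives 16, where the route is rejoined; a single ring-closing metathesis then leads to 17 with no pairing ambiguity.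

2. Step 12 (double hydroboration). The lower ring of 17 is a 4-silyloxy-4H-chromene, a masked benzopyrylium ion, so the Lewis-acidic borane may ionise the C4'–O bond and reduce the cation; facial control may also be incomplete. The fallback sets out from 17: dimethyldioxirane (acetone/CH2Cl2, −40 °C, neutral) should epoxidise both enol ethers anti to the C4 substituents to give bis-epoxide F2, which removes the enol ethers before any Lewis acid is present. DIBAL-H (CH2Cl2, −78 °C) then opens each epoxide at C2 with hydride delivered from the aluminium alkoxide on the same face (cis opening), which returns to the route at 19.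

3. Step 5 (Claisen rearrangement). The allyl aryl ether may ionise instead of rearranging in concert, which would erode the chirality transfer and allow migration to C6'; the flanked C8' position may also react slowly. The fallback sets out from 6 and 7 and forms the C4–C8' bond by copper-mediated anti SN2' substitution. Alcohol 6 is esterified to picolinate F3 (picolinic acid, EDC·HCl, DMAP). Aldehyde 7 is converted into bis(methoxymethyl) ether F4 (MOMCl, iPr2NEt) and then into dimethyl acetal F5 (HC(OMe)3, PPTS, MeOH). F5 is lithiated between the two methoxymethoxy groups (n-BuLi, TMEDA, THF, 0 °C), transmetallated (MgBr2, then CuBr·SMe2, −78 °C) and coupled with F3 (−78 to −40 °C, where the aryl ester should survive). The aryl group should enter anti to the picolinate at the carbon bearing ring A, giving protected diarylbutene F6 with the same C4 configuration and (E)-propenyl group. Aqueous HCl in THF/MeOH removes the two methoxymethyl groups and the acetal and returns to the route at 9.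

Further compounds
F1 | step 11 | lower-chromene upper-ester: 16 with the upper enol ether still an ester (C=O in place of C=CH2) | C/C=C/[C@H](c1c(OCc2ccccc2)ccc2c1OC(c1cc(OCc3ccccc3)c(OCc3ccccc3)c(OCc3ccccc3)c1)=C[C@@H]2O[Si](C)(C)C(C)(C)C)c1ccc(OCc2ccccc2)cc1OC(=O)c1cc(OCc2ccccc2)c(OCc2ccccc2)c(OCc2ccccc2)c1
F2 | step 12 | bis-epoxide of 17: 2,3- and 2',3'-epoxides on the faces opposite the C4 aryl group and the C4' silyl ether | CC(C)(C)[Si](C)(C)O[C@@H]1c2ccc(OCc3ccccc3)c([C@@H]3c4ccc(OCc5ccccc5)cc4O[C@@]4(c5cc(OCc6ccccc6)c(OCc6ccccc6)c(OCc6ccccc6)c5)O[C@@H]34)c2O[C@@]2(c3cc(OCc4ccccc4)c(OCc4ccccc4)c(OCc4ccccc4)c3)O[C@@H]12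
F3 | step 5 | (R)-picolinate of 6 | C[C@@H](OC(=O)c1ccccn1)/C=C/c1ccc(OCc2ccccc2)cc1OC(=O)c1cc(OCc2ccccc2)c(OCc2ccccc2)c(OCc2ccccc2)c1
F4 | step 5 | 2,4-bis(methoxymethoxy)benzaldehyde | COCOc1ccc(C=O)c(OCOC)c1
F5 | step 5 | 1-(dimethoxymethyl)-2,4-bis(methoxymethoxy)benzene | COCOc1ccc(C(OC)OC)c(OCOC)c1
F6 | step 5 | protected diarylbutene: 9 with both lower-ring phenols as methoxymethyl ethers and the formyl group as dimethyl acetal; C4 (S), (E)-propenyl | C/C=C/[C@H](c1c(OCOC)ccc(C(OC)OC)c1OCOC)c1ccc(OCc2ccccc2)cc1OC(=O)c1cc(OCc2ccccc2)c(OCc2ccccc2)c(OCc2ccccc2)c1
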